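Your quick number is fair at the end, but we would watch something else.

| flask | starting material | other conformer | catalyst | remark | time |
|---|---|---|---|---|---|
| south | 0.094 M | 0.50 equiv | 0.74 mol% | run made earlier |  |
| south-west | 0.094 M | 0.50 equiv | 1.7 mol% | run made earlier |  |
| south-east | 0.19 M | 0.50 equiv | 1.1 mol% | run made earlier |  |
| flask | 0.094 M | 0.500 equiv | 1.1 mol% |  | 10 h |

| run | time / h | isomer of the product A / % | target / % |
|---|---|---|---|
| south | 0.833 | 10 | 13 |
| south | 1.50 | 14 | 18 |
| south | 2.50 | 14 | 16 |
| south | 3.00 | 14 | 14 |
| south | 4.00 | 16 | 17 |
| south | 5.00 | 14 | 16 |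
| south | 6.00 | 16 | 19 |
| south-west | 0.333 | 11 | 17 |
| south-west | 1.00 | 19 | 17 |
| south-west | 1.50 | 17 | 18 |
| south-west | 2.50 | 18 | 19 |
| south-west | 4.00 | 21 | 19 |
| south-west | 5.00 | 20 | 17 |
| south-west | 6.00 | 20 | 21 |
| south-east | 0.500 | 15 | 17 |
| south-east | 1.50 | 20 | 17 |
| south-east | 3.00 | 23 | 18 |
| south-east | 4.00 | 21 | 18 |
| south-east | 6.00 | 22 | 18 |

(readings scatter by 1.5 percentage points)

- share of isomer of the product A in isomer of the product A plus target at 1.0 min
- share of isomer of the product A in isomer of the product A plus target at 25 min
- share of isomer of the product A in isomer of the product A plus target at 10 h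



1. Start from a one-step world: each other conformer gives one isomer of the product A (call it A). Then A ends at the conformer's share of the charge, s = 33.3%.
2. The runs end lower, so we define the capture f, the plateau of A divided by s. We read it in the two runs at the flask's concentration. The last readings average 15.3% in the south run and 20.3% in the south-west run.
3. Interpolating on catalyst loading, our reckoning gives the flask A = 17.2%, so f = 51.6%. Target, by the same interpolation, is 18.0%. Taking these plateaus to hold until 10 h, we reckon the flask's share there at 48.9%. We commit to no number at 1.0 min, which is earlier than the first south-west reading at 20 min.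
4. Your forecast says 25% at 1.0 min, 39% at 25 min and 49% at 10 h, noting that “Target levels off near 18% in every run”.
5. The flask gives 14.2%, 32.0% and 48.5%, so the forecast is high by 11 percentage points and 7 points early and right at the end. At 10.0 h the flask's capture is 51.0%, and isomer of the product B, which the readings do not list, holds 48.8%. With the other concentrations as charged, target's forward half-life into isomer of the product B by that step alone, 0.11 h, is shorter than its 0.60 h into side product by that step alone.

    starting material + catalyst → catalyst + target (k = 0.580 M⁻¹ s⁻¹)
    starting material ⇌ other conformer (K = 0.300, k = 9.10 × 10⁻⁵ s⁻¹)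
    starting material + target → side product (k = 0.00340 M⁻¹ s⁻¹)
    target + catalyst ⇌ isomer of the product B + catalyst, rate k4*[catalyst]*[target] forward; the back reaction follows from the equilibrium constant (K = 2.70, k = 1.70 M⁻¹ s⁻¹)
    catalyst + other conformer → catalyst + isomer of the product A (k = 0.180 M⁻¹ s⁻¹)

6. In a neighbouring flask, the same but with 0.200 equiv of other conformer, s is 16.7%, and our f gives A = 8.62%. The computed neighbour holds 11.0% of A at its end, a capture of 65.9%, with a share of 35.8% at 10 h.

The runs stem from a simulated flask with constants of no real substance.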